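## The problem

Target 24 is a monocyclic terpenoid ether of umbelliferone. Its single cyclohexene ring is numbered here C1 (alkene carbon carrying methyl C7), C2 (alkene CH), C3 (CH2), C4 (CH carrying the isovalerate), C5 (CMe2) and C6 (CH carrying the oxymethylene carbon C8, which is joined through oxygen to C7 of the coumarin). There is no ring fusion to lean on. The only two stereocentres, C4 (R) and C6 (S), lie on either side of the quaternary C5, with the C4 oxygen and C8 cis. Neither centre therefore has a stereogenic neighbour: C6 must be set absolutely and then govern C4 across the ring, or C4 must remain adjustable afterwards. The trisubstituted alkene must sit at C1=C2 and not drift to C1=C6 or to the exocyclic position, which argues against cationic or strongly acidic steps. The coumarin lactone (sensitive to hydride, hydroxide and nucleophiles) and the isovalerate (sensitive to hydride and base, and able to migrate to a free C8 hydroxyl) would not survive enolate, hydride or KH chemistry, so both must arrive last under near-neutral conditions; the aryl ether has to be made at a β-branched primary carbon. The enabling feature is that C4 is a homoallylic carbinol carbon (C4–C3–C2=C1), the retron of the 1,3-shift of a 2-vinylcyclobutanol. The atoms C4, C5, C6 and C1 that remain as the cyclobutane are the product of a [2+2] cycloaddition between a Me2C=C=X unit (C4, C5) and an allyl ether (C6, C1 with C8). The quaternary C5 then helps: the cyclobutanone can enolise only toward C1, and the ring-opened aldehyde of the key step cannot enolise at all.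

## Retrosynthesis

**C8–O(aryl) bond.** Target 24 is cut into primary alcohol 22 and umbelliferone 23. This cut comes first because the coumarin is the most fragile part and its phenol is acidic enough for a Mitsunobu etherification. Cutting on the aryl side of the oxygen is not an option, since the coumarin carbon is not activated for substitution. The forward reaction must be an SN2 displacement at a β-branched primary carbon under neutral conditions that spare the ester.

**Ester C–O bond and silyl ether.** Alcohol 22 goes back through silyl ether 21 to cyclohexenol 19 and isovaleryl chloride 20. Acylating before desilylation needs no selectivity between two hydroxyls. What is asked is acylation of a hindered secondary alcohol and a fluoride step in which the ester stays on O4.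

**Key cut: the C3–C4 bond, with the C4–C1 bond re-formed.** Cyclohexenol 19 is traced to 2-vinylcyclobutanol 16, in which C4 is bonded to C1 and the C2=C3 unit is a vinyl group on C1. Against a Diels–Alder or cationic cyclisation, this cut offers three things: one stereocentre (C6) in the precursor, an alkene position fixed by where the methyl group sits, and strain release as the driving force. The forward reaction must break only the C4–C1 bond, close through C3, and place the C4 oxygen cis to the C6 arm.

**C4 carbonyl, C1–C7 bond and C1–C2 bond.** Cyclobutanol 16 comes from ketone 15 by reduction. Ketone 15 comes from ethylidene ketone 12 and iodomethane 13 by α-methylation of the extended enolate. Ketone 12 comes from cyclobutanone 8 and acetaldehyde 9 by aldol condensation. Attaching the vinyl group as an ethylidene and shifting the double bond during methylation uses the fact that 8 has a single enolisable position; it avoids direct vinylation of an enolate. None of the new centres matters, since the C4 and C1 configurations are erased in the key step.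

**The four-membered ring: the C4–C1 and C5–C6 bonds.** Cyclobutanone 8 is cut into amide 5 and allyl silyl ether 2, joined through keteniminium ion 6 and iminium salt 7. This sets C6, the only stereocentre the key step needs, and assembles four ring carbons from two three- and four-carbon pieces. The forward reaction must bond the iminium carbon to the terminal alkene carbon, discriminate the alkene faces through the auxiliary, and leave the ether oxygen alone.

**Amide and silyl ether.** Amide 5 comes from isobutyryl chloride 3 and the twofold-symmetric amine 4. Ether 2 comes from allyl alcohol 1. Both are routine bond formations from commercial materials.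

## Roads not taken

**Alternative 1:** The cut is the C4–O bond, made by oxygen insertion. (1R,5R)-Verbenone A1 would be photoisomerised by 1,3-shift to chrysanthenone A2, the bicyclo[3.1.1] cyclobutanone whose carbonyl C8 spans C4 and C6. Baeyer–Villiger oxidation, with bridgehead C4 migrating with retention, would give bridged lactone A3. Hydride would open A3 to cis diol A4, the primary hydroxyl would be etherified with 23, and the secondary one acylated with 20.

- Merits: about five steps; the cis relationship is enforced by the bicycle; every ring carbon and both stereocentres come from the chiral pool. In step count and in certainty of the cis geometry this road is better than the chosen one.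
- Weak points: the oxygen must insert on the C4 side, but the competing bridgehead C6 is allylic and so the electronically better migrating group; the regiochemistry is at best unselective and may be the wrong one. A peracid would also epoxidise the trisubstituted alkene, while alkaline H2O2 can cleave a strained β,γ-unsaturated cyclobutanone hydrolytically. The photochemical route to A2 can pass through a ring-opened ketene that recloses on either face, which would erode optical purity.
- Comparison: the chosen plan is twice as long, but its ring expansion cannot give a constitutional isomer, because only one bond of the cyclobutanol can break to a stabilised anion and only one terminus can close a six-membered ring.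

**Alternative 2:** The cut is the C1–C6 bond, made by a 1,2-shift. Irradiation of diazo enone A5 in methanol would expel N2, shift alkenyl carbon C1 from the carbonyl carbon (the future C8) to C6, and trap the ketene as ester A6.

- Merits: C4 and its oxygen are in place early and from the chiral pool, so the absolute configuration is not in question. On this point it is better than an auxiliary-controlled cycloaddition whose sense has to be established.
- Weak points: A5 needs a ring enlargement of a chiral-pool cyclohexenone, a gem-dimethyl installation and a diazo transfer beside a quaternary carbon, so it is much longer to reach than cyclobutanol 16. C6 is created by protonation of the ketene adduct, with only remote 1,3-induction from C4 across CMe2. In A6 the C6 hydrogen is both α to the ester and allylic, so it can epimerise, and the alkene can slip into conjugation at C1=C6.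
- Comparison: in the chosen plan C6 is never acidic, and the C4 centre can be corrected at the end.

**Alternative 3:** The cut is the C6–C8 bond. A Lewis acid (SnCl4 or In(OTf)3) would turn methoxymethyl ether A7 into an oxocarbenium ion whose carbon C8 attacks alkene carbon C6; the tertiary C1 cation loses a proton and gives bridged ether A8. Acylative opening of A8 at the primary C8–O bond with 20 would install the isovalerate and leave a C8 leaving group for etherification with 23.

- Merits: the tether from the C4 oxygen delivers C8 to the same face, so the cis relationship is certain, and the route could be as short as six or seven steps. Both points count in its favour against the chosen plan.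
- Weak points: the C1 cation can lose a proton from C2 (wanted) or from methyl C7 (exocyclic alkene), so alkene regiochemistry is not secured. The attacked carbon C6 is neopentyl and the closure is a strained bridging one. The acylative opening needs strong Lewis acid near an acid-sensitive trisubstituted alkene and must distinguish two hindered C–O bonds. The parent alcohol of A7 must be made enantiopure from a β,γ-unsaturated ketone that conjugates easily.
- Comparison: the chosen plan fixes the alkene position through the methyl group on the allyl unit and uses no cationic step.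

Key step: step 7

Assumption: the enantiomer of auxiliary 4 is chosen to induce the (3S) configuration of cyclobutanone 8; both hands of the amine are equally available and nothing else changes with the choice.

## Route

Step 1
Reactants: 1 prop-2-en-1-ol (allyl alcohol)
Product: 2 triisopropyl(prop-2-en-1-yloxy)silane
Conditions: TIPSCl, imidazole, CH2Cl2, 0 °C → rt
Reagents that add atoms: chlorotriisopropylsilane (TIPSCl), CC(C)[Si](Cl)(C(C)C)C(C)C
Why: Standard silylation of a primary alcohol. The TIPS group is chosen because it survives triflate salts, enolates, hydride and KH, and because its bulk keeps the ether oxygen from attacking the keteniminium ion and from accepting the silyl group intramolecularly later.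

Step 2
Reactants: 3 2-methylpropanoyl chloride (isobutyryl chloride); 4 trans-2,5-dimethylpyrrolidine, whichever enantiomer leads to (3S)-8
Product: 5 1-(trans-2,5-dimethylpyrrolidin-1-yl)-2-methylpropan-1-one
Conditions: Et3N, CH2Cl2, 0 °C → rt
Reagents that add atoms: none
Why: N-Acylation of a secondary amine by an acid chloride; the stereocentres of the amine are not touched.

Step 3
Reactants: 5 1-(trans-2,5-dimethylpyrrolidin-1-yl)-2-methylpropan-1-one; 2 triisopropyl(prop-2-en-1-yloxy)silane
Product: 8 (3S)-2,2-dimethyl-3-[(triisopropylsilyloxy)methyl]cyclobutan-1-one, via keteniminium triflate 6 (not isolated), via cyclobutaniminium triflate 7 (not isolated)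
Conditions: Tf2O, 2,4,6-collidine, ClCH2CH2Cl, −20 °C → rt; 2 (excess), 80 °C; then H2O, 60 °C
Reagents that add atoms: water, O
Why: Keteniminium [2+2] cycloaddition (Ghosez type): amide activation gives 6, whose electrophilic central carbon bonds to the terminal CH2 of 2 while the internal alkene carbon closes onto CMe2, so hydrolysis of 7 gives the 3-substituted 2,2-dimethylcyclobutanone and returns amine 4. The C6 stereocentre is set here by the twofold-symmetric pyrrolidine, which makes both directions of approach to the iminium carbon equivalent and leaves one orientation of the alkene substituent less hindered. The hindered TIPS ether oxygen should not compete with the alkene for 6.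

Step 4
Reactants: 8 (3S)-2,2-dimethyl-3-[(triisopropylsilyloxy)methyl]cyclobutan-1-one; 9 acetaldehyde
Product: 12 (3R,4E)-4-ethylidene-2,2-dimethyl-3-[(triisopropylsilyloxy)methyl]cyclobutan-1-one, via lithium aldolate 10 (not isolated), via aldol mesylate 11 (not isolated)
Conditions: LiN(i-Pr)2, THF, −78 °C; MeCHO; MsCl, −78 → 0 °C; DBU, rt
Reagents that add atoms: none
Why: Aldol condensation in one flask: the only possible enolate of 8 (C5 is quaternary) adds to 9, the lithium aldolate is mesylated and DBU effects E1cB elimination. Both aldol epimers eliminate, the alkene geometry (E expected, Z equally usable) is lost in step 5, and the C6 hydrogen is not acidic; the descriptor at C6 changes from S to R only through the priority rules.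

Step 5
Reactants: 12 (3R,4E)-4-ethylidene-2,2-dimethyl-3-[(triisopropylsilyloxy)methyl]cyclobutan-1-one; 13 iodomethane
Product: 15 (3R)-4-ethenyl-2,2,4-trimethyl-3-[(triisopropylsilyloxy)methyl]cyclobutan-1-one (both C4 epimers), via lithium dienolate 14 (not isolated)
Conditions: LiN(i-Pr)2, THF/DMPU, −78 °C; MeI, −78 → 0 °C
Reagents that add atoms: none
Why: Deconjugative α-alkylation: with no α′-hydrogen, the base removes a γ-proton of the ethylidene methyl group, and the extended enolate 14 is methylated at the α-carbon to give the β,γ-unsaturated ketone with methyl and vinyl on C1. Methylation should occur mainly anti to the C6 arm, but this quaternary centre is erased in step 7; 15 has no enolisable hydrogen left, so over-alkylation is impossible.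

Step 6
Reactants: 15 (3R)-4-ethenyl-2,2,4-trimethyl-3-[(triisopropylsilyloxy)methyl]cyclobutan-1-one (both C4 epimers)
Product: 16 (3R)-4-ethenyl-2,2,4-trimethyl-3-[(triisopropylsilyloxy)methyl]cyclobutan-1-ol (epimers at C1 and C4)
Conditions: NaBH4, MeOH, 0 °C
Reagents that add atoms: none
Why: Hydride reduction of a strained and therefore reactive cyclobutanone; the vinyl group and silyl ether are inert. The carbinol configuration is erased in step 7, so the epimer mixture is used as such.

Step 7
Reactants: 16 (3R)-4-ethenyl-2,2,4-trimethyl-3-[(triisopropylsilyloxy)methyl]cyclobutan-1-ol (epimers at C1 and C4)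
Product: 19 (1R,5S)-4,6,6-trimethyl-5-[(triisopropylsilyloxy)methyl]cyclohex-3-en-1-ol, via potassium cyclobutanolate 17 (not isolated), via allylpotassium aldehyde 18 (not isolated)
Conditions: KH, 18-crown-6, THF, 0 → 50 °C; then H2O
Reagents that add atoms: none
Why: KH converts 16 into alkoxide 17, whose oxyanion weakens the adjacent, strained C4–C1 bond; heterolysis gives aldehyde 18 with a methyl-substituted allyl anion still tied to it through C5 and C6, and the allyl terminus C3 then adds to the formyl carbon C4, in sum a 1,3-shift from a four- to a six-membered ring. The closest known reaction type is the alkoxide-accelerated vinylcyclobutane rearrangement of 2-vinylcyclobutanol salts to cyclohex-3-en-1-ols, the small-ring relative of the anionic oxy-Cope acceleration. The cyclohexene closes in a 6-exo-trig mode at the C4 carbonyl with the allyl unit C1–C2–C3 inside the new ring; reclosure through C1 only regenerates 17 and is drained by the strain-free cyclohexenolate. Constitution is secured by the substrate: only the C4–C1 bond can break to a stabilised carbanion (C5 is quaternary), the aldehyde of 18 cannot enolise, and the methyl group fixes the alkene at C1=C2. The new C4 stereocentre is controlled by C6, whose hydrogen is never acidic: the CH2OTIPS arm turns to the allyl face opposite the incoming aldehyde to avoid eclipsing the C1 methyl group (A(1,2) strain). With K+ held in the crown ether the closure should pass through an open transition state in which the carbonyl oxygen points away from the allyl unit, which puts oxygen and arm on the same ring face (cis; both equatorial once the half-chair relaxes). All epimers of 16 converge because the C4 and C1 centres are erased in 18. The TIPS ether is too hindered to migrate to the alkoxide and is inert to KH.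

Step 8
Reactants: 19 (1R,5S)-4,6,6-trimethyl-5-[(triisopropylsilyloxy)methyl]cyclohex-3-en-1-ol; 20 3-methylbutanoyl chloride (isovaleryl chloride)
Product: 21 (1R,5S)-4,6,6-trimethyl-5-[(triisopropylsilyloxy)methyl]cyclohex-3-en-1-yl 3-methylbutanoate
Conditions: pyridine, DMAP (cat.), CH2Cl2, 0 °C → rt
Reagents that add atoms: none
Why: DMAP-catalysed acylation of the secondary C4 alcohol by an acid chloride; the neopentyl position only slows it, and no stereocentre is touched.

Step 9
Reactants: 21 (1R,5S)-4,6,6-trimethyl-5-[(triisopropylsilyloxy)methyl]cyclohex-3-en-1-yl 3-methylbutanoate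
Product: 22 (1R,5S)-5-(hydroxymethyl)-4,6,6-trimethylcyclohex-3-en-1-yl 3-methylbutanoate
Conditions: n-Bu4NF, AcOH, THF, 0 °C → rt
Reagents that add atoms: none
Why: Fluoride cleavage of the primary TIPS ether; acetic acid buffers the liberated C8 alkoxide so that the isovalerate neither migrates from O4 to O8 nor is cleaved.

Step 10
Reactants: 22 (1R,5S)-5-(hydroxymethyl)-4,6,6-trimethylcyclohex-3-en-1-yl 3-methylbutanoate; 23 7-hydroxy-2H-chromen-2-one (umbelliferone)
Product: 24 (1R,5S)-4,6,6-trimethyl-5-{[(2-oxo-2H-chromen-7-yl)oxy]methyl}cyclohex-3-en-1-yl 3-methylbutanoate (CNP0266015.1)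
Conditions: PPh3, DIAD, THF, 0 °C → rt
Reagents that add atoms: none
Why: Mitsunobu etherification: the acidic phenol of 23 (pKa about 8) displaces the oxyphosphonium group at primary C8 by SN2 under neutral conditions that leave the ester, the lactone and the alkene untouched. No stereocentre is involved.

## Compound list

1 | prop-2-en-1-ol (allyl alcohol) | C=CCO | starting material
2 | triisopropyl(prop-2-en-1-yloxy)silane | C=CCO[Si](C(C)C)(C(C)C)C(C)C | intermediate
3 | 2-methylpropanoyl chloride (isobutyryl chloride) | CC(C)C(Cl)=O | starting material
4 | trans-2,5-dimethylpyrrolidine (one enantiomer; the SMILES of 4 to 7 omit its stereocentres) | CC1CCC(C)N1 | starting material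
5 | 1-(trans-2,5-dimethylpyrrolidin-1-yl)-2-methylpropan-1-one | CC(C)C(=O)N1C(C)CCC1C | intermediate
6 | trans-2,5-dimethyl-1-(2-methylprop-1-en-1-ylidene)pyrrolidin-1-ium trifluoromethanesulfonate (keteniminium triflate) | CC(C)=C=[N+]1C(C)CCC1C.[O-]S(=O)(=O)C(F)(F)F | intermediate
7 | 1-{(3S)-2,2-dimethyl-3-[(triisopropylsilyloxy)methyl]cyclobutylidene}-trans-2,5-dimethylpyrrolidin-1-ium trifluoromethanesulfonate | CC1(C)[C@@H](CO[Si](C(C)C)(C(C)C)C(C)C)CC1=[N+]2C(C)CCC2C.[O-]S(=O)(=O)C(F)(F)F | intermediate
8 | (3S)-2,2-dimethyl-3-[(triisopropylsilyloxy)methyl]cyclobutan-1-one | CC1(C)[C@@H](CO[Si](C(C)C)(C(C)C)C(C)C)CC1=O | intermediate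
9 | acetaldehyde | CC=O | starting material
10 | lithium 1-{(2S)-3,3-dimethyl-4-oxo-2-[(triisopropylsilyloxy)methyl]cyclobutyl}ethan-1-olate (aldolate, epimer mixture at the two new centres) | CC([O-])C1C(=O)C(C)(C)[C@H]1CO[Si](C(C)C)(C(C)C)C(C)C.[Li+] | intermediate
11 | 1-{(2S)-3,3-dimethyl-4-oxo-2-[(triisopropylsilyloxy)methyl]cyclobutyl}ethyl methanesulfonate (epimer mixture) | CC(OS(C)(=O)=O)C1C(=O)C(C)(C)[C@H]1CO[Si](C(C)C)(C(C)C)C(C)C | intermediate
12 | (3R,4E)-4-ethylidene-2,2-dimethyl-3-[(triisopropylsilyloxy)methyl]cyclobutan-1-one | C/C=C1\[C@H](CO[Si](C(C)C)(C(C)C)C(C)C)C(C)(C)C1=O | intermediate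
13 | iodomethane | CI | starting material
14 | lithium (3R)-2-ethenyl-4,4-dimethyl-3-[(triisopropylsilyloxy)methyl]cyclobut-1-en-1-olate (dienolate) | C=CC1=C([O-])C(C)(C)[C@H]1CO[Si](C(C)C)(C(C)C)C(C)C.[Li+] | intermediate
15 | (3R)-4-ethenyl-2,2,4-trimethyl-3-[(triisopropylsilyloxy)methyl]cyclobutan-1-one (both C4 epimers) | C=CC1(C)C(=O)C(C)(C)[C@H]1CO[Si](C(C)C)(C(C)C)C(C)C | intermediate
16 | (3R)-4-ethenyl-2,2,4-trimethyl-3-[(triisopropylsilyloxy)methyl]cyclobutan-1-ol (epimers at C1 and C4) | C=CC1(C)C(O)C(C)(C)[C@H]1CO[Si](C(C)C)(C(C)C)C(C)C | intermediate
17 | potassium (3R)-4-ethenyl-2,2,4-trimethyl-3-[(triisopropylsilyloxy)methyl]cyclobutan-1-olate | C=CC1(C)C([O-])C(C)(C)[C@H]1CO[Si](C(C)C)(C(C)C)C(C)C.[K+] | intermediate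
18 | potassium (2Z,4S)-3,5,5-trimethyl-6-oxo-4-[(triisopropylsilyloxy)methyl]hex-2-en-1-ide (ring-opened allyl anion aldehyde) | O=CC(C)(C)[C@@H](CO[Si](C(C)C)(C(C)C)C(C)C)/C(C)=C\[CH2-].[K+] | intermediate
19 | (1R,5S)-4,6,6-trimethyl-5-[(triisopropylsilyloxy)methyl]cyclohex-3-en-1-ol | CC1=CC[C@@H](O)C(C)(C)[C@H]1CO[Si](C(C)C)(C(C)C)C(C)C | intermediate
20 | 3-methylbutanoyl chloride (isovaleryl chloride) | CC(C)CC(Cl)=O | starting material
21 | (1R,5S)-4,6,6-trimethyl-5-[(triisopropylsilyloxy)methyl]cyclohex-3-en-1-yl 3-methylbutanoate | CC1=CC[C@@H](OC(=O)CC(C)C)C(C)(C)[C@H]1CO[Si](C(C)C)(C(C)C)C(C)C | intermediate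
22 | (1R,5S)-5-(hydroxymethyl)-4,6,6-trimethylcyclohex-3-en-1-yl 3-methylbutanoate | CC1=CC[C@@H](OC(=O)CC(C)C)C(C)(C)[C@H]1CO | intermediate
23 | 7-hydroxy-2H-chromen-2-one (umbelliferone) | Oc1ccc2ccc(=O)oc2c1 | starting material
24 | (1R,5S)-4,6,6-trimethyl-5-{[(2-oxo-2H-chromen-7-yl)oxy]methyl}cyclohex-3-en-1-yl 3-methylbutanoate | CC1=CC[C@@H](OC(=O)CC(C)C)C(C)(C)[C@H]1COc1ccc2ccc(=O)oc2c1 | target

## Step count and risks

Total: 10 steps. Longest linear sequence: 9 steps (steps 1 and 3 to 10, or steps 2 and 3 to 10).

**Step 7 (key step).** The most likely failure is poor face discrimination in the ring closure. If K+ is not fully sequestered it can bridge the carbonyl oxygen and the allyl unit, turning the oxygen over the allyl face and giving the C4 epimer. Premature protonation of the allyl anion by adventitious acid would also stop the sequence at the open-chain aldehyde stage. The fallback sets out from 16 and returns at 19. The rearrangement is run as planned, and the mixture of 19 and its epimer (1S,5S)-4,6,6-trimethyl-5-[(triisopropylsilyloxy)methyl]cyclohex-3-en-1-ol F1 is oxidised without separation (Dess–Martin periodinane, NaHCO3, CH2Cl2) to (5S)-4,6,6-trimethyl-5-[(triisopropylsilyloxy)methyl]cyclohex-3-en-1-one F2. This is reduced at once at −78 °C with LiBH(s-Bu)3. In F2 the C6 arm should sit pseudoaxial (A(1,2) strain against C7, no syn-axial partner at trigonal C4) and shield one face of the carbonyl, so the bulky hydride enters from the other side and the hydroxyl ends cis to the arm, giving 19. Buffered oxidation and low-temperature reduction are meant to prevent migration of the alkene into conjugation. C4 is then set by reagent control and no longer by the closure.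

**Step 3.** Facial discrimination by the auxiliary may be incomplete in an intermolecular cycloaddition to a monosubstituted alkene, its sense has to be established, and the ether oxygen could still intercept the keteniminium ion. The fallback leaves the cycloaddition altogether. It does not set out from a compound of the route but from commercial (1S,5S)-4,6,6-trimethylbicyclo[3.1.1]hept-3-en-2-one F3 ((−)-verbenone), and it returns at 8 in five steps instead of three:

- RuCl3 (catalytic) with NaIO4 cleaves the enone to (1S,3R)-3-acetyl-2,2-dimethylcyclobutane-1-carboxylic acid F4.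
- Baeyer–Villiger oxidation with mCPBA (the cyclobutyl carbon migrates with retention) gives (1S,3R)-3-acetoxy-2,2-dimethylcyclobutane-1-carboxylic acid F5.
- LiAlH4 reduces the acid and removes the acetate, giving (1R,3S)-3-(hydroxymethyl)-2,2-dimethylcyclobutan-1-ol F6.
- TIPSCl and imidazole silylate only the primary hydroxyl, giving (1R,3S)-2,2-dimethyl-3-[(triisopropylsilyloxy)methyl]cyclobutan-1-ol F7.
- Dess–Martin oxidation gives 8.

The carboxyl-bearing carbon of F4 becomes C6, so the absolute configuration is fixed by the chiral pool.

**Step 5.** The amide base may add in conjugate fashion to the strained exocyclic enone, or the extended enolate may be methylated at oxygen or at the γ-carbon instead of the α-carbon. The fallback sets out from 8 and returns at 15, reversing the order of the two carbon–carbon bond formations. Ketone 8 is methylated first (LiN(i-Pr)2, then 13) to (3S)-2,2,4-trimethyl-3-[(triisopropylsilyloxy)methyl]cyclobutan-1-one F8. Its enolate adds to 9 to give (3R)-4-(1-hydroxyethyl)-2,2,4-trimethyl-3-[(triisopropylsilyloxy)methyl]cyclobutan-1-one F9. Dehydration with the Burgess reagent gives 15; only the terminal alkene can form because the α-carbon is quaternary.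

**Step 10.** Displacement at the β-branched C8 may be so slow that the activated alcohol is consumed by alkylation of the hydrazide by-product. The fallback sets out from 22 and returns at 24, separating activation from etherification. Alcohol 22 is converted with I2, PPh3 and imidazole into (1R,5S)-5-(iodomethyl)-4,6,6-trimethylcyclohex-3-en-1-yl 3-methylbutanoate F10. This is heated with 23 and Cs2CO3 in DMF (Williamson etherification with the weakly basic phenoxide, which spares the ester) to give 24.

## Further compounds

F1 | step 7 | (1S,5S)-4,6,6-trimethyl-5-[(triisopropylsilyloxy)methyl]cyclohex-3-en-1-ol | CC1=CC[C@H](O)C(C)(C)[C@H]1CO[Si](C(C)C)(C(C)C)C(C)C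
F2 | step 7 | (5S)-4,6,6-trimethyl-5-[(triisopropylsilyloxy)methyl]cyclohex-3-en-1-one | CC1=CCC(=O)C(C)(C)[C@H]1CO[Si](C(C)C)(C(C)C)C(C)C
F3 | step 3 | (1S,5S)-4,6,6-trimethylbicyclo[3.1.1]hept-3-en-2-one ((−)-verbenone) | CC1=CC(=O)[C@H]2C[C@@H]1C2(C)C
F4 | step 3 | (1S,3R)-3-acetyl-2,2-dimethylcyclobutane-1-carboxylic acid | CC(=O)[C@@H]1C[C@H](C(O)=O)C1(C)C
F5 | step 3 | (1S,3R)-3-acetoxy-2,2-dimethylcyclobutane-1-carboxylic acid | CC(=O)O[C@@H]1C[C@H](C(O)=O)C1(C)C
F6 | step 3 | (1R,3S)-3-(hydroxymethyl)-2,2-dimethylcyclobutan-1-ol | O[C@@H]1C[C@H](CO)C1(C)C
F7 | step 3 | (1R,3S)-2,2-dimethyl-3-[(triisopropylsilyloxy)methyl]cyclobutan-1-ol | O[C@@H]1C[C@H](CO[Si](C(C)C)(C(C)C)C(C)C)C1(C)C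
F8 | step 5 | (3S)-2,2,4-trimethyl-3-[(triisopropylsilyloxy)methyl]cyclobutan-1-one (both C4 epimers) | CC1C(=O)C(C)(C)[C@H]1CO[Si](C(C)C)(C(C)C)C(C)C
F9 | step 5 | (3R)-4-(1-hydroxyethyl)-2,2,4-trimethyl-3-[(triisopropylsilyloxy)methyl]cyclobutan-1-one (epimer mixture) | CC(O)C1(C)C(=O)C(C)(C)[C@H]1CO[Si](C(C)C)(C(C)C)C(C)C
F10 | step 10 | (1R,5S)-5-(iodomethyl)-4,6,6-trimethylcyclohex-3-en-1-yl 3-methylbutanoate | CC1=CC[C@@H](OC(=O)CC(C)C)C(C)(C)[C@H]1CI
A1 | alternative 1 | (1R,5R)-4,6,6-trimethylbicyclo[3.1.1]hept-3-en-2-one ((+)-verbenone) | CC1=CC(=O)[C@@H]2C[C@H]1C2(C)C
A2 | alternative 1 | (1S,5R)-2,7,7-trimethylbicyclo[3.1.1]hept-2-en-6-one (chrysanthenone) | CC1=CC[C@@H]2C(C)(C)[C@H]1C2=O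
A3 | alternative 1 | (1S,5R)-2,8,8-trimethyl-6-oxabicyclo[3.2.1]oct-2-en-7-one | CC1=CC[C@@H]2C(C)(C)[C@H]1C(=O)O2
A4 | alternative 1 | (1R,5S)-5-(hydroxymethyl)-4,6,6-trimethylcyclohex-3-en-1-ol | CC1=CC[C@@H](O)C(C)(C)[C@H]1CO
A5 | alternative 2 | (5R)-5-[tert-butyl(dimethyl)silyl]oxy-7-diazo-2,6,6-trimethylcyclohept-2-en-1-one | CC1=CC[C@@H](O[Si](C)(C)C(C)(C)C)C(C)(C)C(=[N+]=[N-])C1=O
A6 | alternative 2 | methyl (1S,5R)-5-[tert-butyl(dimethyl)silyl]oxy-2,6,6-trimethylcyclohex-2-ene-1-carboxylate | CC1=CC[C@@H](O[Si](C)(C)C(C)(C)C)C(C)(C)[C@H]1C(=O)OC
A7 | alternative 3 | (4R)-4-(methoxymethoxy)-1,3,3-trimethylcyclohex-1-ene | CC1=CC(C)(C)[C@H](OCOC)CC1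
A8 | alternative 3 | (1S,5R)-2,8,8-trimethyl-6-oxabicyclo[3.2.1]oct-2-ene | CC1=CC[C@@H]2C(C)(C)[C@H]1CO2
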